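- At early times I watch two rates in Wednesday's flask. Substrate Q turns into X at 2.09 mM h⁻¹, and reagent E turns into Z at 1.90 mM h⁻¹.

| setting | Wednesday's | Monday's |
|---|---|---|
| Q | 10 mM | 10 mM |
| E | 1.10 equiv | 1.10 equiv |
| temperature | 25 °C | 5 °C |
| time | 20 h | 20 h |

1. the best flask by amount of X, in percent of the Q charged; "all alike" if 1.5 percentage points covers them all (Wednesday's / Monday's / all alike)
2. amount of X at the end, in percent of the Q charged, Wednesday's
3. amount of X at the end, in percent of the Q charged, Monday's

- percent here means Q units held: one Q.X.Z counts as two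
- at 25 °C the constants are as listed, elsewhere as the activation energies and enthalpies make them

    Q ⇌ X (K1 = 12, k1 = 5.8 × 10⁻⁵ s⁻¹, Ea1 = 95.0 kJ mol⁻¹, ΔH1 = −5.00 kJ mol⁻¹)
    E → Z (k2 = 4.8 × 10⁻⁵ s⁻¹, Ea2 = 93.0 kJ mol⁻¹)
    X + Z → X.Z (k3 = 0.043 M⁻¹ s⁻¹, Ea3 = 45.0 kJ mol⁻¹)
    Q + X.Z → Q.X.Z (k4 = 0.0042 M⁻¹ s⁻¹, Ea4 = 63.0 kJ mol⁻¹)
    X → D (k5 = 6.2 × 10⁻⁵ s⁻¹, Ea5 = 93.0 kJ mol⁻¹)
    (constants at 25 °C)

- Apart from the way back to Q, X leaves in two ways. It decays to D with constant 6.2 × 10⁻⁵ s⁻¹, and it joins Z to give X.Z with constant 0.043 M⁻¹ s⁻¹. With Z present, the second is a pseudo-first-order loss whose constant grows with Z.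
- The decay constant over the joining constant gives 1.44 mM. I call this the crossing level Z×: the amount of Z at which X goes equally to X.Z and to D. Above it, X goes mainly to X.Z.
- Monday's flask is colder. Its decay and its E → Z step share one activation energy and slow by 15. Its joining step slows by 3.7. So Monday's Z× falls to 0.358 mM.
- At its starting rate, and if none were eaten, Z reaches Z× after 0.759 h in Wednesday's flask. In Monday's flask that takes 2.80 h. Both crossings come early, so I expect Z to be the main drain on X for most of each run.
- The making of X slows as Q is spent. I reckon that slowing as a first-order decay of the forward step. On that reckoning, Wednesday's rate falls to 1.54% of its start.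
- Monday's forward step slows by 15.7, so on the same reckoning its rate falls just to 76.7% of its start.
- I put X at the end near making over loss, with Z taken as uneaten. In Wednesday's flask, with E wholly turned to Z, that gives 0.167%. In Monday's flask it gives 8.31%. So I commit to Monday's flask holding more X.
- The forecast names Monday's, with 0.2% for Wednesday's and 12% for Monday's, on the ground that “X peaks early and is then drained by excess Z and by decay to D”.
- The simulation gives Monday's as the best flask, with 0.182% for Wednesday's and 12.5% for Monday's.

- In Wednesday's flask Z stands at 4.74 mM after 20.0 h, which is 3.29 times Z×, and X goes to X.Z 3.3 times as fast as to D; the flask ends with X.Z at 47.9% and D at 28.9%. With 0.660 equiv of E, the same flask ends with Z at 1.76 mM, just 1.22 times Z×, and D at 43.4% stands above X.Z at 37.7%.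

The numbers are assumed; what happens was integrated by code.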